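A catalyst turn has no fixed length. It stretches as substrate and reagent fall, so a starting turnover rate times the run time overshoots.

- north: substrate 0.055 M; reagent 0.600 equiv; free catalyst 0.5 mol%; time 10 h
- north-east: substrate 0.055 M; reagent 0.600 equiv; free catalyst 1.5 mol%; time 10 h

    substrate + free catalyst → catalyst intermediate A (k1 = 0.10 M⁻¹ s⁻¹)
    catalyst intermediate A → catalyst intermediate B (k2 = 0.0068 s⁻¹)
    catalyst intermediate C → free catalyst + target (k3 = 0.0077 s⁻¹)
    substrate + catalyst intermediate A → spent catalyst (k4 = 3.2 × 10⁻⁴ M⁻¹ s⁻¹)
    reagent + catalyst intermediate B ⇌ catalyst intermediate C (K5 = 33 M⁻¹, k5 = 3.0 M⁻¹ s⁻¹)

- which of these there is most of at the end, counted by the substrate in it, north (catalyst intermediate B / target / catalyst intermediate A / substrate)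
- which of these there is most of at the end, counted by the substrate in it, north-east (catalyst intermediate B / target / catalyst intermediate A / substrate)
- final amount of the leader among these, as a percentage of the substrate charged, in north
- final amount of the leader among these, as a percentage of the substrate charged, in north-east

Let f be the fraction of substrate left. Each turn removes one substrate and one reagent, so c(reagent) follows f. A turn has three parts: entry of substrate, which scales as one over c(substrate); the two first-order steps, 277 s together; and capture of reagent, which scales as one over c(reagent).

Summing the turn time over the substrate consumed gives the bill: entry term 182 s times ln(1/f), plus the fixed time times (1 − f), plus capture term 77.6 s times ln(reagent charged / reagent left). The flask pays with its budget, loading times run time: 180 s in north and 540 s in north-east. The catalyst is counted as alive throughout.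

- f = 0.7: entry 64.8 s, fixed 83.1 s, reagent 53.8 s; bill 202 s
- f = 0.5: entry 126 s, fixed 138 s, reagent 139 s; bill 404 s

Down the rows, the reagent column grows 2.58 times and the entry column 1.94 times. North's budget is smaller than the upper bill, so north stops above that row. Read straight from f = 1, north leaves 73.2% substrate, and substrate leads.

North-east's budget exceeds the lower bill, so it passes the middle and nears the limit of the limiting reagent, f = 0.400. With the first two columns taken there, the rest of the budget falls on the reagent column, which leaves 6.92% of the reagent. Target then reaches 55.8%, and target leads.

The forecast gives substrate at 74% in north and target at 55% in north-east, saying “the catalyst manages only about 50 turnovers in 10 h”.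

The simulation gives substrate at 74.1% in north and target at 55.7% in north-east, with 7.1% of the reagent left there. The bill for north's standing substrate is 170 s, less than the budget by 5.44%. Spent catalyst in north stands at 6.75% of the catalyst at 5.00 h. The flask like north with 0.3 mol% of free catalyst has a budget of 108 s; read straight against the upper bill, it leaves 84.0% substrate, and that flask holds 83.8%.

The constants were chosen freely, and the outcome is calculated.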